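**Strategy.** The route rests on disconnecting C16–C17, the bond between the allylic carbinol carbon of the side chain and the geranyl CH2. The key step is a lithiation–borylation: the N,N-diisopropylcarbamate of the C16 allylic alcohol is lithiated enantioselectively with sBuLi/(+)-sparteine, borylated with (E)-geranyl pinacolboronate, and the geranyl group then shifts from boron to C16 with loss of the carbamate; oxidation gives the (16R)-alcohol. One operation joins the twenty-carbon ring fragment to the ten-carbon unit, sets C16 and preserves the C18=C19 geometry. It exploits the C14=C15 alkene flanking C16 and the preformed geranyl alkene. Ring stereocentres C6, C10 and C11 stem from one catalytic conjugate addition; a temporary cyclohexenone (ring A′) fixes the C2=C7 geometry.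

Key step: step 17

Remark (locants): iridal-type numbering is used: C1 aldehyde carbon, C2 its α-carbon (methyl C25), C3–C5 the acetoxypropyl arm (O on C3), ring C6 (CH)–C7 (alkylidene)–C8–C9–C10 (carbinol)–C11 (quaternary), side chain C12–C24 with C16 the acetoxy carbon. "Cb" = C(O)N(iPr)2, "TES" = SiEt3.

Assumption: sBuLi/(+)-sparteine removes the pro-R hydrogen at C16 of the 2-alkenyl carbamate (mirror image of the pro-S preference of (–)-sparteine with O-alkyl carbamates); if the allylic system shows the opposite sense, (–)-sparteine is used instead.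

**Step 1**
Reactants: 1 4-methoxy-2-methylphenol
Product: 2 4,4-dimethoxy-2-methylcyclohexa-2,5-dien-1-one
Conditions: PhI(OAc)2, MeOH, 0 °C
Reagents that add atoms: methanol (CO)
Why: Oxidative dearomatisation of a para-alkoxyphenol in methanol traps the phenoxenium ion at C4 as the quinone monoketal.

**Step 2**
Reactants: 2 4,4-dimethoxy-2-methylcyclohexa-2,5-dien-1-one
Product: 3 4,4-dimethoxy-2-methylcyclohex-2-en-1-one
Conditions: H2 (1 atm), RhCl(PPh3)3 (cat.), benzene, 25 °C
Reagents that add atoms: none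
Why: Homogeneous hydrogenation with RhCl(PPh3)3 should reduce the unhindered disubstituted alkene of the cross-conjugated dienone much faster than the methyl-bearing trisubstituted one.

**Step 3**
Reactants: 4 pent-1-en-3-one
Product: 6 2-(2-bromoethyl)-2-ethyl-5,5-dimethyl-1,3-dioxane, via 1-bromopentan-3-one 5 (not isolated)
Conditions: HBr (gas), CH2Cl2, 0 °C; then 2,2-dimethylpropane-1,3-diol, TsOH (cat.), 4 Å MS, 25 °C
Reagents that add atoms: hydrogen bromide (Br); 2,2-dimethylpropane-1,3-diol (OCC(C)(C)CO)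
Why: Conjugate hydrobromination of the vinyl ketone followed by acid-catalysed ketalisation masks the ketone as a dioxane that tolerates Grignard formation.

**Step 4**
Reactants: 3 4,4-dimethoxy-2-methylcyclohex-2-en-1-one; 6 2-(2-bromoethyl)-2-ethyl-5,5-dimethyl-1,3-dioxane
Product: 9 (2S,3S)-3-[2-(2-ethyl-5,5-dimethyl-1,3-dioxan-2-yl)ethyl]-4,4-dimethoxy-2-methyl-2-(prop-2-en-1-yl)cyclohexan-1-one, via Grignard reagent 7 (not isolated), via magnesium enolate 8 (not isolated)
Conditions: 6, Mg, THF, 25 °C (gives 7); CuBr·SMe2 (5 mol %), 1-[2-(diphenylphosphino)ferrocenyl]ethyldicyclohexylphosphine (Josiphos, 6 mol %; the antipode that gives 3S is used), tBuOMe, –78 °C; then allyl bromide, DMPU, –78 → 0 °C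
Reagents that add atoms: allyl bromide (C=CCBr)
Why: Copper-catalysed asymmetric conjugate addition of the Grignard reagent sets C6 under catalyst control, and the magnesium enolate is allylated anti to the new C6 arm, so the C11 quaternary centre forms with the allyl group trans to that arm (substrate control).

**Step 5**
Reactants: 9 ketone from step 4
Product: 10 (1S,2S,3S)-3-[2-(2-ethyl-5,5-dimethyl-1,3-dioxan-2-yl)ethyl]-4,4-dimethoxy-1,2-dimethyl-2-(prop-2-en-1-yl)cyclohexan-1-ol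
Conditions: MeLi, Et2O, –78 °C
Reagents that add atoms: methyllithium ([Li]C)
Why: 1,2-Addition should occur by axial attack on the chair with equatorial C6 arm and allyl group, anti to the axial C11 methyl, so the new C10 methyl is cis to the allyl group and the hydroxyl cis to the C11 methyl.

**Step 6**
Reactants: 10 tertiary alcohol
Product: 12 (1S,2S,3S)-3-[2-(2-ethyl-5,5-dimethyl-1,3-dioxan-2-yl)ethyl]-2-(3-hydroxypropyl)-4,4-dimethoxy-1,2-dimethylcyclohexan-1-ol, via B-alkyl-9-BBN adduct 11 (not isolated)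
Conditions: 9-BBN, THF, 0 → 25 °C; then NaOH, H2O2, 0 °C
Reagents that add atoms: hydrogen peroxide (OO)
Why: Anti-Markovnikov hydroboration–oxidation of the only alkene gives the primary alcohol.

**Step 7**
Reactants: 12 diol
Product: 14 ethyl (2E)-5-[(1S,2S,6S)-6-[2-(2-ethyl-5,5-dimethyl-1,3-dioxan-2-yl)ethyl]-2-hydroxy-5,5-dimethoxy-1,2-dimethylcyclohexyl]-2-methylpent-2-enoate, via aldehyde 13 (not isolated)
Conditions: (COCl)2, DMSO, CH2Cl2, –78 °C; Et3N; then Ph3P=C(Me)CO2Et, 25 → 40 °C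
Reagents that add atoms: ethyl 2-(triphenylphosphoranylidene)propanoate (CCOC(=O)C(C)=P(c1ccccc1)(c1ccccc1)c1ccccc1)
Why: Swern oxidation cannot over-oxidise the aldehyde or its lactol with the C10 hydroxyl, and the stabilised ylide intercepts the open form in an (E)-selective Wittig olefination.

**Step 8**
Reactants: 14 enoate
Product: 15 (2E)-5-[(1S,2S,6S)-6-[2-(2-ethyl-5,5-dimethyl-1,3-dioxan-2-yl)ethyl]-2-hydroxy-5,5-dimethoxy-1,2-dimethylcyclohexyl]-2-methylpent-2-en-1-ol
Conditions: iBu2AlH, CH2Cl2, –78 °C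
Reagents that add atoms: none
Why: Hydride 1,2-reduction of the enoate gives the allylic alcohol and leaves both ketals untouched.

**Step 9**
Reactants: 15 allylic alcohol
Product: 16 (2E)-5-[(1S,2S,6S)-6-[2-(2-ethyl-5,5-dimethyl-1,3-dioxan-2-yl)ethyl]-2-hydroxy-5,5-dimethoxy-1,2-dimethylcyclohexyl]-2-methylpent-2-en-1-yl N,N-di(propan-2-yl)carbamate
Conditions: iPr2NC(O)Cl, Et3N, DMAP (cat.), CH2Cl2, reflux
Reagents that add atoms: N,N-diisopropylcarbamoyl chloride (CC(C)N(C(C)C)C(Cl)=O)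
Why: Carbamoylation is selective for the primary allylic hydroxyl over the hindered tertiary one and installs the group that later directs the lithiation while serving as a robust protecting group.

**Step 10**
Reactants: 16 carbamate
Product: 18 (2E)-5-[(1S,2S,8aR)-2-hydroxy-1,2,5-trimethyl-6-oxo-1,2,3,4,6,7,8,8a-octahydronaphthalen-1-yl]-2-methylpent-2-en-1-yl N,N-di(propan-2-yl)carbamate, via diketone 17 (not isolated)
Conditions: 1 M HCl, THF, 25 °C; then pyrrolidine, AcOH, toluene, 60 °C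
Reagents that add atoms: water (O)
Why: Acid unmasks both ketones and the enamine-mediated intramolecular aldol condensation (second stage of a Robinson annulation) closes ring A′, which forces C1 and C6 to be cis on the new C2=C7 double bond, the mildly acidic conditions being chosen to avoid enolisation toward C6.

**Step 11**
Reactants: 18 octalone
Product: 20 7-hydroxy derivative of 18 (hydroxyl on C4 in iridal locants; both epimers), via dipotassium dienolate 19 (not isolated)
Conditions: KN(SiMe3)2 (2.2 equiv), THF, –78 °C; then 3-phenyl-2-(phenylsulfonyl)oxaziridine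
Reagents that add atoms: 3-phenyl-2-(phenylsulfonyl)oxaziridine (O=S(=O)(c1ccccc1)N1OC1c1ccccc1)
Why: Kinetic deprotonation at the α′-carbon gives the cross-conjugated dienolate, which is hydroxylated by the oxaziridine (Davis oxidation), and the new C4 configuration is irrelevant.

**Step 12**
Reactants: 20 α′-hydroxy enone
Product: 21 methyl (2Z)-2-[(2R,3S,4S)-3-[(3E)-5-(CbO)-4-methylpent-3-en-1-yl]-4-hydroxy-3,4-dimethyl-2-(2-oxoethyl)cyclohexylidene]propanoate (in equilibrium with its C10–O lactol)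
Conditions: Pb(OAc)4, MeOH–benzene (1:1), 0 °C
Reagents that add atoms: methanol (CO)
Why: Criegee-type cleavage of the α-ketol through its methanol hemiketal opens ring A′, so C1 emerges as the methyl ester and C4 as the aldehyde with the (2Z)-geometry retained.

**Step 13**
Reactants: 21 ester aldehyde
Product: 22 methyl (2Z)-2-[(2R,3S,4S)-3-[(3E)-5-(CbO)-4-methylpent-3-en-1-yl]-4-hydroxy-3,4-dimethyl-2-(prop-2-en-1-yl)cyclohexylidene]propanoate
Conditions: Ph3PCH3Br, KOtBu (excess), THF, 0 °C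
Reagents that add atoms: methyltriphenylphosphonium bromide (C[P+](c1ccccc1)(c1ccccc1)c1ccccc1.[Br-])
Why: Wittig methylenation converts the aldehyde (or its lactol) into the allyl arm that carries C3–C5, while the hindered tetrasubstituted enoate does not react.

**Step 14**
Reactants: 22 ester
Product: 23 (2E)-5-[(1S,2S,6R)-2-hydroxy-5-[(2Z)-1-hydroxypropan-2-ylidene]-1,2-dimethyl-6-(prop-2-en-1-yl)cyclohexyl]-2-methylpent-2-en-1-yl N,N-di(propan-2-yl)carbamate
Conditions: iBu2AlH (excess), CH2Cl2, –78 °C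
Reagents that add atoms: none
Why: The conjugated methyl ester is reduced to the primary allylic alcohol at low temperature, where the hindered N,N-diisopropylcarbamate is inert.

**Step 15**
Reactants: 23 diol
Product: 24 bis(triethylsilyl) ether of 23 (TES on the C1 and C10 oxygens)
Conditions: Et3SiOTf, 2,6-lutidine, CH2Cl2, –78 → 0 °C
Reagents that add atoms: triethylsilyl trifluoromethanesulfonate (CC[Si](CC)(CC)OS(=O)(=O)C(F)(F)F)
Why: The silyl triflate silylates both the primary allylic and the hindered tertiary hydroxyl, removing every acidic proton before the lithiation.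

**Step 16**
Reactants: 25 geranyl acetate
Product: 26 2-[(2E)-3,7-dimethylocta-2,6-dien-1-yl]-4,4,5,5-tetramethyl-1,3,2-dioxaborolane
Conditions: bis(pinacolato)diboron, Pd2(dba)3 (cat.), DMSO, 50 °C
Reagents that add atoms: bis(pinacolato)diboron (CC1(C)OB(OC1(C)C)B1OC(C)(C)C(C)(C)O1)
Why: Palladium-catalysed Miyaura-type borylation of the allylic acetate proceeds through the π-allyl complex with boron delivered to the unsubstituted terminus and retention of the (E)-geometry.

**Step 17**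
Reactants: 24 bis-silylated allylic carbamate; 26 geranyl pinacolboronate
Product: 30 (3E,5R,7E)-1-[(1S,2S,6R)-1,2-dimethyl-6-(prop-2-en-1-yl)-2-(TESO)-5-[(2Z)-1-(TESO)propan-2-ylidene]cyclohexyl]-4,8,12-trimethyltrideca-3,7,11-trien-5-ol, via lithiated carbamate 27 (not isolated), via lithium boronate complex 28 (not isolated), via allylic pinacol boronate 29 (not isolated)
Conditions: sBuLi, (+)-sparteine, Et2O, –78 °C; 26, –78 °C; MgBr2·OEt2, then 25 °C; then NaOH, H2O2, THF, 0 °C
Reagents that add atoms: hydrogen peroxide (OO)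
Why: sBuLi/(+)-sparteine removes one enantiotopic C16 hydrogen of the carbamate (complex-induced, allylically stabilised lithiation), the organolithium 27 adds to the boron of 26 with retention to give boronate 28, and on warming the geranyl CH2 migrates from boron to C16 anti to the departing carbamate (inversion), forming the C16–C17 bond in 29 before stereoretentive oxidation gives 30. The closest known reaction type is the lithiation–borylation of O-alkyl and O-alkenyl carbamates with a Matteson-type 1,2-metallate rearrangement. No ring is closed. The new stereocentre C16 is set by the chiral diamine (reagent control) and relayed through retention, inversion and retention to the R configuration. The step needs α- rather than γ-borylation of the allyl anion, which carbamate chelation of lithium at C16 and the substituents crowding C14 and C15 should secure, and lithiation at C16 rather than at the silyloxy-bearing C1, which the directing carbamate should secure. The (E)-C18=C19 alkene is untouched because C17 migrates as an sp3 carbon without allylic transposition.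

**Step 18**
Reactants: 30 (16R)-alcohol
Product: 32 diol: 30 with the allyl arm converted into 3-hydroxypropyl (C3–OH), via B-alkyl-9-BBN adduct 31 (not isolated)
Conditions: 9-BBN (excess), THF, 0 → 25 °C; then NaOH, H2O2, 0 °C
Reagents that add atoms: hydrogen peroxide (OO)
Why: 9-BBN should hydroborate the monosubstituted terminal alkene far faster than the tri- and tetrasubstituted alkenes, and oxidation gives the C3 alcohol.

**Step 19**
Reactants: 32 diol
Product: 33 3,16-diacetate of 32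
Conditions: Ac2O, pyridine, DMAP (cat.), CH2Cl2, 0 → 25 °C
Reagents that add atoms: acetic anhydride (CC(=O)OC(C)=O)
Why: DMAP-catalysed acyl transfer acetylates the primary C3 and secondary C16 hydroxyls, the C1 and C10 oxygens being silylated.

**Step 20**
Reactants: 33 bis-silyl diacetate
Product: 34 (2Z,6R,10S,11S,14E,16R,18E)-3,16-diacetoxy-1,10-dihydroxy compound (C1 allylic alcohol of the target)
Conditions: HF·pyridine, pyridine, THF, 0 → 25 °C
Reagents that add atoms: none
Why: Buffered fluoride-mediated desilylation removes both triethylsilyl groups without touching the acetates.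

**Step 21**
Reactants: 34 allylic alcohol
Product: 35 target CNP0146964.1, (2Z,6R,10S,11S,14E,16R,18E)-3,16-diacetoxy-10-hydroxy enal
Conditions: MnO2, CH2Cl2, 25 °C
Reagents that add atoms: none
Why: Allylic oxidation with MnO2 converts the primary allylic alcohol into the enal with retention of the tetrasubstituted (2Z)-alkene, the tertiary alcohol and the acetates being inert.

**Compound list**

1 | 4-methoxy-2-methylphenol | COc1ccc(O)c(C)c1 | starting material
2 | 4,4-dimethoxy-2-methylcyclohexa-2,5-dien-1-one | COC1(OC)C=CC(=O)C(C)=C1 | intermediate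
3 | 4,4-dimethoxy-2-methylcyclohex-2-en-1-one | COC1(OC)CCC(=O)C(C)=C1 | intermediate
4 | pent-1-en-3-one | CCC(=O)C=C | starting material
5 | 1-bromopentan-3-one | CCC(=O)CCBr | intermediate (not isolated)
6 | 2-(2-bromoethyl)-2-ethyl-5,5-dimethyl-1,3-dioxane | CCC1(CCBr)OCC(C)(C)CO1 | intermediate
7 | [2-(2-ethyl-5,5-dimethyl-1,3-dioxan-2-yl)ethyl]magnesium bromide | CCC1(CC[Mg]Br)OCC(C)(C)CO1 | intermediate (not isolated)
8 | bromomagnesium enolate of the conjugate adduct (C6 S) | CCC1(OCC(C)(C)CO1)CC[C@@H]2C(OC)(OC)CCC(O[Mg]Br)=C2C | intermediate (not isolated)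
9 | (2S,3S)-3-[2-(2-ethyl-5,5-dimethyl-1,3-dioxan-2-yl)ethyl]-4,4-dimethoxy-2-methyl-2-(prop-2-en-1-yl)cyclohexan-1-one | CCC1(OCC(C)(C)CO1)CC[C@@H]2C(OC)(OC)CCC(=O)[C@@]2(C)CC=C | intermediate
10 | (1S,2S,3S)-3-[2-(2-ethyl-5,5-dimethyl-1,3-dioxan-2-yl)ethyl]-4,4-dimethoxy-1,2-dimethyl-2-(prop-2-en-1-yl)cyclohexan-1-ol | CCC1(OCC(C)(C)CO1)CC[C@@H]2C(OC)(OC)CC[C@](C)(O)[C@@]2(C)CC=C | intermediate
11 | B-alkyl-9-borabicyclo[3.3.1]nonane adduct of 10 (boron on the terminal carbon) | CCC1(OCC(C)(C)CO1)CC[C@@H]2C(OC)(OC)CC[C@](C)(O)[C@@]2(C)CCCB3C4CCCC3CCC4 | intermediate (not isolated)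
12 | (1S,2S,3S)-3-[2-(2-ethyl-5,5-dimethyl-1,3-dioxan-2-yl)ethyl]-2-(3-hydroxypropyl)-4,4-dimethoxy-1,2-dimethylcyclohexan-1-ol | CCC1(OCC(C)(C)CO1)CC[C@@H]2C(OC)(OC)CC[C@](C)(O)[C@@]2(C)CCCO | intermediate
13 | 3-[(1S,2S,6S)-6-[2-(2-ethyl-5,5-dimethyl-1,3-dioxan-2-yl)ethyl]-2-hydroxy-5,5-dimethoxy-1,2-dimethylcyclohexyl]propanal | CCC1(OCC(C)(C)CO1)CC[C@@H]2C(OC)(OC)CC[C@](C)(O)[C@@]2(C)CCC=O | intermediate (not isolated)
14 | ethyl (2E)-5-[(1S,2S,6S)-6-[2-(2-ethyl-5,5-dimethyl-1,3-dioxan-2-yl)ethyl]-2-hydroxy-5,5-dimethoxy-1,2-dimethylcyclohexyl]-2-methylpent-2-enoate | CCC1(OCC(C)(C)CO1)CC[C@@H]2C(OC)(OC)CC[C@](C)(O)[C@@]2(C)CC/C=C(\C)C(=O)OCC | intermediate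
15 | (2E)-5-[(1S,2S,6S)-6-[2-(2-ethyl-5,5-dimethyl-1,3-dioxan-2-yl)ethyl]-2-hydroxy-5,5-dimethoxy-1,2-dimethylcyclohexyl]-2-methylpent-2-en-1-ol | CCC1(OCC(C)(C)CO1)CC[C@@H]2C(OC)(OC)CC[C@](C)(O)[C@@]2(C)CC/C=C(\C)CO | intermediate
16 | N,N-di(propan-2-yl)carbamate of 15 | CCC1(OCC(C)(C)CO1)CC[C@@H]2C(OC)(OC)CC[C@](C)(O)[C@@]2(C)CC/C=C(\C)COC(=O)N(C(C)C)C(C)C | intermediate
17 | (2E)-5-[(1S,2S,6S)-2-hydroxy-1,2-dimethyl-5-oxo-6-(3-oxopentyl)cyclohexyl]-2-methylpent-2-en-1-yl N,N-di(propan-2-yl)carbamate | CCC(=O)CC[C@@H]1C(=O)CC[C@](C)(O)[C@@]1(C)CC/C=C(\C)COC(=O)N(C(C)C)C(C)C | intermediate (not isolated)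
18 | (2E)-5-[(1S,2S,8aR)-2-hydroxy-1,2,5-trimethyl-6-oxo-1,2,3,4,6,7,8,8a-octahydronaphthalen-1-yl]-2-methylpent-2-en-1-yl N,N-di(propan-2-yl)carbamate | O=C1CC[C@@H]2C(=C1C)CC[C@](C)(O)[C@@]2(C)CC/C=C(\C)COC(=O)N(C(C)C)C(C)C | intermediate
19 | dipotassium salt of 18 (C10 alkoxide and cross-conjugated C1–C4 dienolate) | [K+].[K+].[O-]C1=CC[C@@H]2C(=C1C)CC[C@](C)([O-])[C@@]2(C)CC/C=C(\C)COC(=O)N(C(C)C)C(C)C | intermediate (not isolated)
20 | 7-hydroxy derivative of 18 (α′-hydroxy enone, both C7 epimers) | O=C1C(O)C[C@@H]2C(=C1C)CC[C@](C)(O)[C@@]2(C)CC/C=C(\C)COC(=O)N(C(C)C)C(C)C | intermediate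
21 | methyl (2Z)-2-[(2R,3S,4S)-3-[(3E)-5-(CbO)-4-methylpent-3-en-1-yl]-4-hydroxy-3,4-dimethyl-2-(2-oxoethyl)cyclohexylidene]propanoate | O=CC[C@@H]1/C(=C(/C)C(=O)OC)CC[C@](C)(O)[C@@]1(C)CC/C=C(\C)COC(=O)N(C(C)C)C(C)C | intermediate
22 | methyl (2Z)-2-[(2R,3S,4S)-3-[(3E)-5-(CbO)-4-methylpent-3-en-1-yl]-4-hydroxy-3,4-dimethyl-2-(prop-2-en-1-yl)cyclohexylidene]propanoate | C=CC[C@@H]1/C(=C(/C)C(=O)OC)CC[C@](C)(O)[C@@]1(C)CC/C=C(\C)COC(=O)N(C(C)C)C(C)C | intermediate
23 | (2E)-5-[(1S,2S,6R)-2-hydroxy-5-[(2Z)-1-hydroxypropan-2-ylidene]-1,2-dimethyl-6-(prop-2-en-1-yl)cyclohexyl]-2-methylpent-2-en-1-yl N,N-di(propan-2-yl)carbamate | C=CC[C@@H]1/C(=C(/C)CO)CC[C@](C)(O)[C@@]1(C)CC/C=C(\C)COC(=O)N(C(C)C)C(C)C | intermediate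
24 | bis(triethylsilyl) ether of 23 (C1–OTES, C10–OTES) | C=CC[C@@H]1/C(=C(/C)CO[Si](CC)(CC)CC)CC[C@](C)(O[Si](CC)(CC)CC)[C@@]1(C)CC/C=C(\C)COC(=O)N(C(C)C)C(C)C | intermediate
25 | geranyl acetate, (2E)-3,7-dimethylocta-2,6-dien-1-yl acetate | CC(C)=CCC/C(C)=C/COC(C)=O | starting material
26 | 2-[(2E)-3,7-dimethylocta-2,6-dien-1-yl]-4,4,5,5-tetramethyl-1,3,2-dioxaborolane | CC(C)=CCC/C(C)=C/CB1OC(C)(C)C(C)(C)O1 | intermediate
27 | (16R)-16-lithio derivative of 24 (sparteine complex) | C=CC[C@@H]1/C(=C(/C)CO[Si](CC)(CC)CC)CC[C@](C)(O[Si](CC)(CC)CC)[C@@]1(C)CC/C=C(\C)[C@@H]([Li])OC(=O)N(C(C)C)C(C)C | intermediate (not isolated)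
28 | lithium boronate complex (C16 bound to B(pin)(geranyl), carbamate still on C16) | [Li+].C=CC[C@@H]1/C(=C(/C)CO[Si](CC)(CC)CC)CC[C@](C)(O[Si](CC)(CC)CC)[C@@]1(C)CC/C=C(\C)[C@@H]([B-]2(C/C=C(\C)CCC=C(C)C)OC(C)(C)C(C)(C)O2)OC(=O)N(C(C)C)C(C)C | intermediate (not isolated)
29 | secondary allylic pinacol boronate (B on C16, C16–C17 bond formed) | C=CC[C@@H]1/C(=C(/C)CO[Si](CC)(CC)CC)CC[C@](C)(O[Si](CC)(CC)CC)[C@@]1(C)CC/C=C(\C)[C@H](B2OC(C)(C)C(C)(C)O2)C/C=C(\C)CCC=C(C)C | intermediate (not isolated)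
30 | (3E,5R,7E)-1-[(1S,2S,6R)-1,2-dimethyl-6-(prop-2-en-1-yl)-2-(TESO)-5-[(2Z)-1-(TESO)propan-2-ylidene]cyclohexyl]-4,8,12-trimethyltrideca-3,7,11-trien-5-ol | C=CC[C@@H]1/C(=C(/C)CO[Si](CC)(CC)CC)CC[C@](C)(O[Si](CC)(CC)CC)[C@@]1(C)CC/C=C(\C)[C@@H](C/C=C(\C)CCC=C(C)C)O | intermediate
31 | B-alkyl-9-borabicyclo[3.3.1]nonane adduct of 30 (boron on C3; C16 hydroxyl drawn free) | B1(C2CCCC1CCC2)CCC[C@@H]3/C(=C(/C)CO[Si](CC)(CC)CC)CC[C@](C)(O[Si](CC)(CC)CC)[C@@]3(C)CC/C=C(\C)[C@@H](C/C=C(\C)CCC=C(C)C)O | intermediate (not isolated)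
32 | 3,16-diol: 30 with 3-hydroxypropyl in place of the allyl arm | OCCC[C@@H]1/C(=C(/C)CO[Si](CC)(CC)CC)CC[C@](C)(O[Si](CC)(CC)CC)[C@@]1(C)CC/C=C(\C)[C@@H](C/C=C(\C)CCC=C(C)C)O | intermediate
33 | 3,16-diacetate of 32 | CC(=O)OCCC[C@@H]1/C(=C(/C)CO[Si](CC)(CC)CC)CC[C@](C)(O[Si](CC)(CC)CC)[C@@]1(C)CC/C=C(\C)[C@@H](C/C=C(\C)CCC=C(C)C)OC(C)=O | intermediate
34 | (2Z,6R,10S,11S,14E,16R,18E)-3,16-diacetoxy-1,10-diol (C1 allylic alcohol) | CC(=O)OCCC[C@@H]1/C(=C(/C)CO)CC[C@](C)(O)[C@@]1(C)CC/C=C(\C)[C@@H](C/C=C(\C)CCC=C(C)C)OC(C)=O | intermediate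
35 | CNP0146964.1, (2Z,6R,10S,11S,14E,16R,18E)-3,16-diacetoxy-10-hydroxy enal | CC(=O)OCCC[C@@H]1/C(=C(/C)C=O)CC[C@](C)(O)[C@@]1(C)CC/C=C(\C)[C@@H](C/C=C(\C)CCC=C(C)C)OC(C)=O | target

**Step count.** Total: 21 steps. Longest linear sequence: 19 steps (steps 1, 2, 4–15, 17–21).

**Steps most likely to fail**

Step 17. The lithiated allyl carbamate may lose its configuration before it is trapped, boron may be delivered to the γ-carbon C14, or the boronate may revert before the 1,2-shift. The fallback sets out from 24 and returns at 30. The carbamate is cleaved reductively with LiAlH4 (THF, 0 → 25 °C) to the primary allylic alcohol F1, and MnO2 gives the (E)-enal F2. Geranylbarium chloride (geranyl chloride, activated Ba from BaI2 and lithium biphenylide, THF, –78 °C) adds through its α-carbon with retention of the (E)-geometry to give the C16-epimeric alcohols F3. Dess–Martin periodinane (NaHCO3) gives the enone F4. Corey–Bakshi–Shibata reduction with (S)-1-methyl-3,3-diphenyltetrahydropyrrolo[1,2-c][1,3,2]oxazaborole and catecholborane (toluene, –78 °C) then sets C16 by reagent control and gives 30.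

Step 4. The β-carbon is flanked by the ketal, so conversion may be low, facial selectivity of the catalyst poor, or the enolate may be allylated on oxygen. The fallback sets out from 3 and 6 and returns at 9. The same addition–allylation is run without chiral ligand (CuBr·SMe2, THF, –78 °C; allyl bromide, DMPU) and gives 9 together with its enantiomer F5. Reagent-controlled Corey–Bakshi–Shibata reduction of this racemate ((S)-oxazaborolidine, BH3·SMe2) gives the diastereomeric alcohols (1R,2S,3S)-alcohol F6 and (1R,2R,3R)-alcohol F7, which are separated by chromatography. Oxidation of F6 with Dess–Martin periodinane returns enantiopure 9.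

Step 5. The methyl nucleophile may attack from the equatorial direction on the face of the C11 methyl, or the ketone may be enolised instead. The fallback sets out from 9 and returns at 10. Corey–Chaykovsky epoxidation with dimethylsulfonium methylide (Me3SI, KN(SiMe3)2, THF, 0 °C), which has a stronger intrinsic preference for axial delivery of carbon, gives the spiro-epoxide F8. LiEt3BH (THF, 0 °C) opens it at the CH2 terminus to give 10.

**Further compounds**

F1 | step 17 | (2E)-5-[(1S,2S,6R)-1,2-dimethyl-6-(prop-2-en-1-yl)-2-(TESO)-5-[(2Z)-1-(TESO)propan-2-ylidene]cyclohexyl]-2-methylpent-2-en-1-ol | C=CC[C@@H]1/C(=C(/C)CO[Si](CC)(CC)CC)CC[C@](C)(O[Si](CC)(CC)CC)[C@@]1(C)CC/C=C(\C)CO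
F2 | step 17 | (2E)-enal corresponding to F1 (C16 aldehyde) | C=CC[C@@H]1/C(=C(/C)CO[Si](CC)(CC)CC)CC[C@](C)(O[Si](CC)(CC)CC)[C@@]1(C)CC/C=C(\C)C=O
F3 | step 17 | C16-epimeric mixture of alcohol 30 | C=CC[C@@H]1/C(=C(/C)CO[Si](CC)(CC)CC)CC[C@](C)(O[Si](CC)(CC)CC)[C@@]1(C)CC/C=C(\C)C(O)C/C=C(\C)CCC=C(C)C
F4 | step 17 | C16 ketone (enone) corresponding to 30 | C=CC[C@@H]1/C(=C(/C)CO[Si](CC)(CC)CC)CC[C@](C)(O[Si](CC)(CC)CC)[C@@]1(C)CC/C=C(\C)C(=O)C/C=C(\C)CCC=C(C)C
F5 | step 4 | (2R,3R)-enantiomer of ketone 9 (formed with 9 as the racemate) | CCC1(OCC(C)(C)CO1)CC[C@H]2C(OC)(OC)CCC(=O)[C@]2(C)CC=C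
F6 | step 4 | (1R,2S,3S)-3-[2-(2-ethyl-5,5-dimethyl-1,3-dioxan-2-yl)ethyl]-4,4-dimethoxy-2-methyl-2-(prop-2-en-1-yl)cyclohexan-1-ol | CCC1(OCC(C)(C)CO1)CC[C@@H]2C(OC)(OC)CC[C@@H](O)[C@@]2(C)CC=C
F7 | step 4 | (1R,2R,3R)-3-[2-(2-ethyl-5,5-dimethyl-1,3-dioxan-2-yl)ethyl]-4,4-dimethoxy-2-methyl-2-(prop-2-en-1-yl)cyclohexan-1-ol | CCC1(OCC(C)(C)CO1)CC[C@H]2C(OC)(OC)CC[C@@H](O)[C@]2(C)CC=C
F8 | step 5 | spiro-epoxide of 9 at C10 (CH2 on the face of the allyl group, O on the face of the C11 methyl) | CCC1(OCC(C)(C)CO1)CC[C@@H]2C(OC)(OC)CC[C@@]3(CO3)[C@@]2(C)CC=C
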